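A direct plan would close the chromone first and build the isochromanone last. Eugenin A1 would be iodinated at C6 to 6-iodoeugenin A2,
which would be Heck-coupled with racemic methyl 3-hydroxy-2-methylpent-4-enoate A3 to the β-keto ester A4. After silyl enolisation,
A4 and ethyl (R)-5-hydroxyhex-2-ynoate A5 would give the benzene ring and the lactone in one Diels–Alder/aromatisation pot.
Weakest steps: (a) the closing benzannulation/lactonisation: a tetrasubstituted ketene-acetal diene would have to add to a β-alkyl ynoate at 135 °C,
beside a chromone that silyl triflate can activate, and a hexasubstituted benzene and all the material would ride on this last step;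
(b) the Heck arylation: an iodide flanked by OH and OMe would have to couple with a base-labile aldol (retro-aldol, dehydration);
(c) the aldol run-up to A4: two stereocentres would be made only to be erased, and a simple resorcylic ring would be built atom by atom instead of being bought.

**Retrosynthetic overview**
Rings: A/C are the benzo and pyranone rings of the chromone, B/D the benzo and lactone rings of the isochromanone. The target is a 2,2'-methylenebisphenol: the CH2 bridge joins C6 of ring A (ortho to 5-OH) and C5 of ring B (ortho to 6-OH), two phenol-ortho carbons of like, nucleophilic polarity.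
Key disconnection: the C6(ring A)–CH2 bond. The polarity of the benzylic carbon on ring B is reversed as an ortho-quinone methide (from a C5 acetoxymethyl group, carbon from formaldehyde), which unprotected eugenin captures in the last step.
Ring order: D closes first, in one step and with the stereocentre, by C–H alkylation/lactonisation of a bought benzoic acid (ring B) with (R)-propylene oxide; C closes separately (eugenin); the key step closes no ring.
The design therefore needs no benzannulation of a hexasubstituted ring, no metal coupling at the hindered C6 and no throw-away stereocentres, and it joins two halves instead of running one line.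

Key step: step 5

Remark: 2,4-dimethoxy-3-methylbenzoic acid and 2',6'-dihydroxy-4'-methoxyacetophenone are taken as catalogue compounds; eugenin is made in one step so that the route does not depend on its supply.

Step 1
Reactants: 1 2,4-dimethoxy-3-methylbenzoic acid; 2 (R)-propylene oxide (3 equiv)
Product: 4 (R)-6,8-dimethoxy-3,7-dimethyl-3,4-dihydro-1H-isochromen-1-one, via hydroxy acid 3 (not isolated)
Conditions: Pd(OAc)2 (5 mol %), N-acetyl-tert-leucine (10 mol %), KOAc (1 equiv), (CF3)2CHOH, 75 °C, sealed tube
Reagents that add atoms: none
Why: Carboxylate-directed ortho C–H alkylation/lactonisation of a benzoic acid with a terminal epoxide under divalent palladium catalysis: palladation can occur only at C6 (the other ortho position carries OMe), the aryl–palladium bond opens the epoxide at its CH2 carbon and the hydroxyl of 3 closes ring D on the acid with loss of water, so the oxygen-bearing stereocentre of 2 is never a reacting centre and becomes C3 with R configuration.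

Step 2
Reactants: 4 (R)-6,8-dimethoxy-3,7-dimethyl-3,4-dihydro-1H-isochromen-1-one
Product: 5 (R)-6,8-dihydroxy-3,7-dimethyl-3,4-dihydro-1H-isochromen-1-one
Conditions: BBr3 (4 equiv), CH2Cl2, −78 °C to rt; then H2O
Reagents that add atoms: none
Why: Lewis-acid cleavage of aryl methyl ethers with BBr3 (bromide attacks the O-methyl carbons, the peri-chelated 8-OMe first), which leaves the lactone C–O bond and C3 untouched.

Step 3
Reactants: 5 (R)-6,8-dihydroxy-3,7-dimethyl-3,4-dihydro-1H-isochromen-1-one; 6 formaldehyde (37% aqueous, 3 equiv)
Product: 8 [(3R)-6,8-dihydroxy-3,7-dimethyl-1-oxo-3,4-dihydro-1H-isochromen-5-yl]methyl acetate, via hydroxymethyl phenol 7 (not isolated)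
Conditions: NaOAc, AcOH, 80 °C
Reagents that add atoms: acetic acid, CC(=O)O
Why: Lederer–Manasse hydroxymethylation with in-situ acetolysis (acetoxymethylation) at C5, the only unsubstituted carbon of ring B, ortho to 6-OH and para to 8-OH, a transformation known for 2,4-dihydroxy-3-methylacetophenone, which carries the same substitution pattern; no stereocentre is formed and C3 is not affected.

Step 4
Reactants: 9 2',6'-dihydroxy-4'-methoxyacetophenone; 10 ethyl acetate (excess)
Product: 12 eugenin (5-hydroxy-7-methoxy-2-methyl-4H-chromen-4-one), via 1,3-diketone 11 (not isolated)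
Conditions: NaH (5 equiv), THF, reflux; then conc. HCl, MeOH, reflux
Reagents that add atoms: none
Why: Crossed Claisen condensation of the acetophenone polyanion with ethyl acetate followed by acid cyclodehydration closes ring C, and because the two phenols of 9 are equivalent by symmetry only one chromone can form.

Step 5
Reactants: 8 [(3R)-6,8-dihydroxy-3,7-dimethyl-1-oxo-3,4-dihydro-1H-isochromen-5-yl]methyl acetate; 12 eugenin (2.5 equiv)
Product: 14 (R)-6,8-dihydroxy-5-[(5-hydroxy-7-methoxy-2-methyl-4-oxo-4H-chromen-6-yl)methyl]-3,7-dimethyl-3,4-dihydro-1H-isochromen-1-one (CNP0180307.1), via ortho-quinone methide 13 (not isolated)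
Conditions: 12, MgCl2 (3 equiv), Et3N (6 equiv), THF, rt, 30 min; then 8 in THF added over 2 h, 60 °C; 1 M HCl work-up
Reagents that add atoms: none
Why: Triethylamine and MgCl2 convert the phenols into magnesium phenoxides; the phenoxide of 8 expels acetate (E1cB) to give the ortho-quinone methide 13 (C5=CH2, C6=O), whose oxygen stays on the magnesium that also carries the 5-phenoxide of 12, and the ortho carbon C6 of ring A adds to the exocyclic CH2 in a cyclic transition state, after which tautomerisation restores both aromatic rings. The closest known reaction types are the biomimetic capture of ortho-quinone methides released from ortho-acetoxymethyl phenols by carbon nucleophiles and the ortho-specific coupling of magnesium phenoxides with such methides to 2,2'-methylenebisphenols. No ring is closed and no stereocentre is made; C3 is remote, carries no acidic hydrogen and is not touched. The step needs C6 over C8 (and over C3 of ring C), C- over O-alkylation and mono- over bis-alkylation: the only free hydroxyl of 12 is 5-OH and its only open ortho position is C6, whereas C8 lies between OMe and the ring oxygen and has no metal-binding neighbour; O-adducts are benzyl aryl ethers that should revert to 13 under the conditions, and the excess of 12 should suppress a second alkylation at C8. Ring B of 8 has no free CH, so 13 cannot condense with its own precursor through carbon.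

**Compound list**
1 | 2,4-dimethoxy-3-methylbenzoic acid | COc1ccc(C(=O)O)c(OC)c1C | starting material
2 | (R)-propylene oxide | C[C@@H]1CO1 | starting material
3 | (R)-6-(2-hydroxypropyl)-2,4-dimethoxy-3-methylbenzoic acid (not isolated) | COc1cc(C[C@@H](C)O)c(C(=O)O)c(OC)c1C | intermediate
4 | (R)-6,8-dimethoxy-3,7-dimethyl-3,4-dihydro-1H-isochromen-1-one | COc1cc2C[C@@H](C)OC(=O)c2c(OC)c1C | intermediate
5 | (R)-6,8-dihydroxy-3,7-dimethyl-3,4-dihydro-1H-isochromen-1-one | Oc1cc2C[C@@H](C)OC(=O)c2c(O)c1C | intermediate
6 | formaldehyde | C=O | starting material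
7 | (R)-6,8-dihydroxy-5-(hydroxymethyl)-3,7-dimethyl-3,4-dihydro-1H-isochromen-1-one (not isolated) | OCc1c(O)c(C)c(O)c2c1C[C@@H](C)OC2=O | intermediate
8 | [(3R)-6,8-dihydroxy-3,7-dimethyl-1-oxo-3,4-dihydro-1H-isochromen-5-yl]methyl acetate | CC(=O)OCc1c(O)c(C)c(O)c2c1C[C@@H](C)OC2=O | intermediate
9 | 2',6'-dihydroxy-4'-methoxyacetophenone | CC(=O)c1c(O)cc(OC)cc1O | starting material
10 | ethyl acetate | CCOC(C)=O | starting material
11 | 1-(2,6-dihydroxy-4-methoxyphenyl)butane-1,3-dione (not isolated) | CC(=O)CC(=O)c1c(O)cc(OC)cc1O | intermediate
12 | eugenin, 5-hydroxy-7-methoxy-2-methyl-4H-chromen-4-one | COc1cc(O)c2c(c1)oc(C)cc2=O | intermediate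
13 | (3R)-8-hydroxy-3,7-dimethyl-5-methylidene-3,4-dihydro-1H-isochromene-1,6(5H)-dione, ortho-quinone methide (not isolated) | C=C1C(=O)C(C)=C(O)C2=C1C[C@@H](C)OC2=O | intermediate
14 | (R)-6,8-dihydroxy-5-[(5-hydroxy-7-methoxy-2-methyl-4-oxo-4H-chromen-6-yl)methyl]-3,7-dimethyl-3,4-dihydro-1H-isochromen-1-one | COc1cc2oc(C)cc(=O)c2c(O)c1Cc1c(O)c(C)c(O)c2c1C[C@@H](C)OC2=O | target

**Step count and risks**
Total step count: 5. Longest linear sequence: 4 steps (1, 2, 3, 5).

Steps most likely to fail, riskiest first:

Step 5. Regiocontrol may be lost: capture of the methide through C8 or twice (C6 and C8), or oligomerisation of the methide through oxygen before the C–C bond forms. Fallback (sets out from 5, returns at 14): the bridge carbon is brought on the chromone side, where symmetry fixes its position. 4-Hydroxy-2,6-dimethoxybenzaldehyde F1 is C-acetylated ortho to its hydroxyl (Ac2O, BF3·OEt2; the two ortho positions are equivalent) to 3-acetyl-4-hydroxy-2,6-dimethoxybenzaldehyde F2. N,N-Dimethylacetamide dimethyl acetal (toluene, 110 °C) then closes ring C on the only hydroxyl to give 5,7-dimethoxy-2-methyl-4-oxo-4H-chromene-6-carbaldehyde F3. Reductive Friedel–Crafts benzylation of 5 with F3 (Et3SiH, CF3CO2H, CH2Cl2), in which 5 can react only at C5, gives (R)-5-[(5,7-dimethoxy-2-methyl-4-oxo-4H-chromen-6-yl)methyl]-6,8-dihydroxy-3,7-dimethyl-3,4-dihydro-1H-isochromen-1-one F4. BCl3 (CH2Cl2, −78 to 0 °C) cleaves only the peri-chelated 5-OMe and returns 14.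

Step 1. Catalyst turnover may be lost through chelation of palladium by the electron-rich ortho-methoxy acid, or the epoxide may be consumed by solvolysis before C–H alkylation. Fallback (sets out from 1, returns at 4): directed ortho-lithiation instead of catalytic C–H activation. 1 is converted via 2,4-dimethoxy-3-methylbenzoyl chloride F5 ((COCl)2, cat. DMF, CH2Cl2) into 2,4-dimethoxy-N,3-dimethylbenzamide F6 (MeNH2, THF). Double deprotonation (s-BuLi, TMEDA, THF, −78 °C; lithiation at C6, the only free position ortho to the amide) and opening of 2 at its CH2 carbon give (R)-6-(2-hydroxypropyl)-2,4-dimethoxy-N,3-dimethylbenzamide F7. F7 lactonises with loss of methylamine (TsOH, toluene, reflux) to 4, with the stereocentre again untouched.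

Step 3. Over-condensation may occur: ionisation of the benzylic acetate under the acidic conditions of its formation and alkylation of unreacted 5 at C5. Fallback (sets out from 5, returns at 13): aminomethylation with preformed dimethylmethylideneammonium iodide (CH2Cl2, rt) gives the Mannich base (R)-5-[(dimethylamino)methyl]-6,8-dihydroxy-3,7-dimethyl-3,4-dihydro-1H-isochromen-1-one F8, which does not ionise under the conditions of its formation. Heated with the magnesium phenoxide of 12 (MgCl2, Et3N, toluene, 100 °C), F8 loses dimethylamine to give 13, which is captured as in step 5.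

Further compounds
F1 | step 5 | 4-hydroxy-2,6-dimethoxybenzaldehyde | COc1cc(O)cc(OC)c1C=O
F2 | step 5 | 3-acetyl-4-hydroxy-2,6-dimethoxybenzaldehyde | COc1cc(O)c(C(C)=O)c(OC)c1C=O
F3 | step 5 | 5,7-dimethoxy-2-methyl-4-oxo-4H-chromene-6-carbaldehyde | COc1cc2oc(C)cc(=O)c2c(OC)c1C=O
F4 | step 5 | (R)-5-[(5,7-dimethoxy-2-methyl-4-oxo-4H-chromen-6-yl)methyl]-6,8-dihydroxy-3,7-dimethyl-3,4-dihydro-1H-isochromen-1-one | COc1cc2oc(C)cc(=O)c2c(OC)c1Cc1c(O)c(C)c(O)c2c1C[C@@H](C)OC2=O
F5 | step 1 | 2,4-dimethoxy-3-methylbenzoyl chloride | COc1ccc(C(=O)Cl)c(OC)c1C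
F6 | step 1 | 2,4-dimethoxy-N,3-dimethylbenzamide | CNC(=O)c1ccc(OC)c(C)c1OC
F7 | step 1 | (R)-6-(2-hydroxypropyl)-2,4-dimethoxy-N,3-dimethylbenzamide | CNC(=O)c1c(C[C@@H](C)O)cc(OC)c(C)c1OC
F8 | step 3 | (R)-5-[(dimethylamino)methyl]-6,8-dihydroxy-3,7-dimethyl-3,4-dihydro-1H-isochromen-1-one | CN(C)Cc1c(O)c(C)c(O)c2c1C[C@@H](C)OC2=O
A1 | direct plan | eugenin, 5-hydroxy-7-methoxy-2-methyl-4H-chromen-4-one | Cc1cc(=O)c2c(O)cc(OC)cc2o1
A2 | direct plan | 6-iodoeugenin, 5-hydroxy-6-iodo-7-methoxy-2-methyl-4H-chromen-4-one | Cc1cc(=O)c2c(O)c(I)c(OC)cc2o1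
A3 | direct plan | methyl 3-hydroxy-2-methylpent-4-enoate (racemic, syn/anti mixture) | COC(=O)C(C)C(O)C=C
A4 | direct plan | methyl 5-(5-hydroxy-7-methoxy-2-methyl-4-oxo-4H-chromen-6-yl)-2-methyl-3-oxopentanoate (racemic) | COC(=O)C(C)C(=O)CCc1c(OC)cc2oc(C)cc(=O)c2c1O
A5 | direct plan | ethyl (R)-5-hydroxyhex-2-ynoate | CCOC(=O)C#CC[C@@H](C)O
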